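**Retrosynthetic overview**
1. The 18-membered macrolactone is opened at the enoate C=C (ring-closing metathesis of the oxolane C3 acrylate onto a terminal vinyl group); the acid side chain is cut at its Z-alkene (Wittig, ylide from (S)-citramalic acid); the oxazole C2–CH2 bond by B-alkyl Suzuki–Miyaura coupling to a purchased 2-chlorooxazole; the CH(OMe) carbon by chelate-controlled Grignard addition.
2. Key disconnection: the C2–C3 and C4–C5 bonds of the bromo-oxolane are made together by [3+2] cycloaddition of a six-membered carbonyl ylide (Rh carbenoid of an achiral keto diazoacetate) with (E)-2-bromoethenyl acetate.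
3. Enabling feature: ring oxygen O1 lies between C2 (one H; its CH(OMe) neighbour can be a carboxyl carbon) and quaternary C5, whose methyl is cis to that C2 carbon. The two can therefore be tied as a lactone (C2, C=O, O, CH2, C5, O1 = a 1,4-dioxan-2-one), which fixes the ylide geometry; C3–O and C4–Br are trans, i.e. an E-alkene.
4. Ring order: dioxanone and oxolane together (key step) → lactone opened, its CH2O reduced to the C5 methyl → oxazole (bought ring) attached → macrolactone closed last.

Key step: step 7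

Assumption (chemistry): the sense of asymmetric induction of the chiral dirhodium carboxylate in step 7 is to be established on the first run; the route is written for the catalyst enantiomer that gives 12 as drawn.

**Route**

Step 1
Reactants: 1 but-3-en-1-ol; 2 4-methoxybenzyl chloride
Product: 3 1-[(but-3-en-1-yloxy)methyl]-4-methoxybenzene
Conditions: NaH, Bu4NI (cat.), THF, 0 °C → rt
Reagents that add atoms: none
Why: Williamson etherification gives a PMB ether that can later be removed oxidatively in the presence of silyl ethers.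

Step 2
Reactants: 3 1-[(but-3-en-1-yloxy)methyl]-4-methoxybenzene
Product: 4 rac-4-[(4-methoxybenzyl)oxy]butane-1,2-diol
Conditions: K2OsO4·2H2O (cat.), N-methylmorpholine N-oxide, acetone/H2O, rt
Reagents that add atoms: N-methylmorpholine N-oxide, C[N+]1([O-])CCOCC1; water, O
Why: Upjohn dihydroxylation of the terminal alkene; the racemic carbinol carbon becomes a ketone in step 4, so no stereocontrol is needed.

Step 3
Reactants: 4 rac-4-[(4-methoxybenzyl)oxy]butane-1,2-diol
Product: 6 rac-2-hydroxy-4-[(4-methoxybenzyl)oxy]butyl diazoacetate, via bromoacetate 5 (not isolated)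
Conditions: BrCH2COBr, 2,4,6-collidine, THF, −78 °C; then TsNHNHTs, DBU, 0 °C
Reagents that add atoms: bromoacetyl bromide, BrCC(Br)=O; N,N'-ditosylhydrazine, Cc1ccc(cc1)S(=O)(=O)NNS(=O)(=O)c1ccc(C)cc1
Why: Low-temperature acylation should be selective for the primary hydroxyl, and the bromoacetate is turned into the diazoacetate by N-alkylation of ditosylhydrazine and double sulfinate elimination (ditosylhydrazine diazoacetate synthesis).

Step 4
Reactants: 6 rac-2-hydroxy-4-[(4-methoxybenzyl)oxy]butyl diazoacetate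
Product: 7 4-[(4-methoxybenzyl)oxy]-2-oxobutyl diazoacetate
Conditions: Dess–Martin periodinane, pyridine, CH2Cl2, 0 °C → rt
Reagents that add atoms: none
Why: Buffered Dess–Martin oxidation of the secondary alcohol, which an acceptor-stabilised diazo ester should tolerate, gives the achiral keto diazoacetate.

Step 5
Reactants: 8 but-3-yn-2-one
Product: 9 (E)-4-bromobut-3-en-2-one
Conditions: HBr (33% in AcOH), CH2Cl2, 0 °C → rt
Reagents that add atoms: hydrogen bromide, Br
Why: Conjugate hydrobromination of the ynone, in which the adduct should equilibrate under acid by addition–elimination to the more stable E-β-bromo enone.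

Step 6
Reactants: 9 (E)-4-bromobut-3-en-2-one
Product: 10 (E)-2-bromoethenyl acetate
Conditions: CF3CO3H [from (CF3CO)2O and H2O2·urea], Na2HPO4, CH2Cl2, 0 °C
Reagents that add atoms: trifluoroperacetic acid, OOC(=O)C(F)(F)F
Why: Baeyer–Villiger oxidation in which the alkenyl group should migrate in preference to methyl with retention of the double-bond geometry, while the electron-poor C=C resists epoxidation.

Step 7
Reactants: 7 4-[(4-methoxybenzyl)oxy]-2-oxobutyl diazoacetate; 10 (E)-2-bromoethenyl acetate
Product: 12 7-exo-acetoxy-6-endo-bromo-5-{2-[(4-methoxybenzyl)oxy]ethyl}-3,8-dioxabicyclo[3.2.1]octan-2-one, via carbonyl ylide 11 (not isolated)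
Conditions: Rh2(TCPTTL)4 (dirhodium tetrakis[N-tetrachlorophthaloyl-tert-leucinate], 1 mol %, used as whichever enantiomer delivers the drawn configuration), 10 (5 equiv), PhCF3, 25 °C, 7 added over 6 h
Reagents that add atoms: none
Why: Proposed new method: loss of N2 from 7 at the dirhodium centre gives an electrophilic carbenoid that is captured by a lone pair of the ketone oxygen through the ester tether to give the 1,4-dioxan-2-one carbonyl ylide 11, which adds suprafacially across the C=C of 10 in a concerted [3+2] cycloaddition that forms both C–C bonds of the oxolane. The closest known reaction type is the dirhodium-carboxylate-catalysed cyclisation–cycloaddition of 1-diazo-2,5-diones (six-membered carbonyl ylides) with alkenes, vinyl ethers and alkynes, including enantioselective versions with N-phthaloyl amino acid dirhodium catalysts; new here are the ester tether and a trans-2-bromovinyl ester as the 2π partner. The dioxanone ring closes by attack of oxygen on the carbenoid carbon (six-membered closure that also makes the O1–C2 bond), and the oxolane closes by the intermolecular [3+2] addition across the C–O–C dipole, which gives the bridged bicycle. The lactone bridge forces the carboxyl carbon on C2 and the CH2O group on C5 (the future methyl) to be cis, the E-geometry of 10 is transferred to the trans O/Br relation at C3/C4 with acetoxy exo and bromine endo, and the absolute sense comes from the chiral catalyst to which the ylide stays associated. The step needs regioselectivity, expected from polarity (the nucleophilic CHBr carbon of the enol ester bonds to the oxocarbenium-like ketone carbon, the CH(OAc) carbon to the ester-stabilised carbanion carbon), exo placement of the larger acetoxy group, and trapping of the ylide faster than 1,4-proton shift or dimerisation, which slow addition of 7 into excess 10 should secure.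

Step 8
Reactants: 12 bicyclic bromo acetate lactone
Product: 13 oxolane diol N-methoxy-N-methylamide
Conditions: MeNH(OMe)·HCl, AlMe3, CH2Cl2, 0 °C → rt
Reagents that add atoms: N,O-dimethylhydroxylamine hydrochloride, CNOC.Cl
Why: Aluminium-amide aminolysis (Weinreb amide formation) opens the bridged lactone and cleaves the acetate in the same operation without forming a free alkoxide that could displace the trans bromide.

Step 9
Reactants: 13 oxolane diol N-methoxy-N-methylamide
Product: 14 primary tosylate
Conditions: TsCl, Et3N, Me3N·HCl (cat.), CH2Cl2, 0 °C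
Reagents that add atoms: p-toluenesulfonyl chloride, Cc1ccc(cc1)S(Cl)(=O)=O
Why: Sulfonylation should be selective for the primary hydroxyl over the flanked secondary one, and the tosylate serves as protecting group now and as leaving group for the reduction to methyl in step 19.

Step 10
Reactants: 14 primary tosylate
Product: 15 triethylsilyl ether tosylate amide
Conditions: Et3SiOTf, 2,6-lutidine, CH2Cl2, −78 °C
Reagents that add atoms: triethylsilyl triflate, CC[Si](CC)(CC)OS(=O)(=O)C(F)(F)F
Why: Silylation under non-basic triflate/lutidine conditions masks the C3 hydroxyl before any strongly basic step, so that no alkoxide anti to the C4 bromide is ever formed.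

Step 11
Reactants: 15 triethylsilyl ether tosylate amide
Product: 16 oxolane-2-carbaldehyde
Conditions: i-Bu2AlH, THF, −78 °C
Reagents that add atoms: none
Why: Reduction of the N-methoxy-N-methylamide stops at the chelated hemiaminal and gives the α-alkoxy aldehyde, while sulfonate, bromide and silyl ether are inert at −78 °C.

Step 12
Reactants: 17 methyl (R)-3-hydroxy-2-methylpropanoate
Product: 18 methyl (R)-3-[(tert-butyldiphenylsilyl)oxy]-2-methylpropanoate
Conditions: t-BuPh2SiCl, imidazole, DMF, rt
Reagents that add atoms: tert-butyl(chloro)diphenylsilane, CC(C)(C)[Si](Cl)(c1ccccc1)c1ccccc1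
Why: Standard silylation of the Roche ester; its stereocentre becomes the ring CH(CH3) of the target.

Step 13
Reactants: 18 methyl (R)-3-[(tert-butyldiphenylsilyl)oxy]-2-methylpropanoate
Product: 19 (R)-3-[(tert-butyldiphenylsilyl)oxy]-2-methylpropanal
Conditions: i-Bu2AlH, CH2Cl2, −78 °C
Reagents that add atoms: none
Why: Partial reduction of the ester at low temperature gives the configurationally usable α-methyl aldehyde, which is taken on at once.

Step 14
Reactants: 19 (R)-3-[(tert-butyldiphenylsilyl)oxy]-2-methylpropanal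
Product: 20 (S)-tert-butyl[(2-methylbut-3-en-1-yl)oxy]diphenylsilane
Conditions: Ph3PCH3Br, KOt-Bu, THF, 0 °C
Reagents that add atoms: methyltriphenylphosphonium bromide, C[P+](c1ccccc1)(c1ccccc1)c1ccccc1.[Br-]
Why: Wittig methylenation is fast enough to outrun epimerisation of the α-stereocentre (the descriptor changes only through priorities).

Step 15
Reactants: 20 (S)-tert-butyl[(2-methylbut-3-en-1-yl)oxy]diphenylsilane
Product: 21 (S)-2-methylbut-3-en-1-ol
Conditions: HF·pyridine, THF, 0 °C → rt
Reagents that add atoms: none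
Why: Fluoride-mediated desilylation frees the primary alcohol without touching the allylic stereocentre.

Step 16
Reactants: 21 (S)-2-methylbut-3-en-1-ol
Product: 22 (S)-4-iodo-3-methylbut-1-ene
Conditions: I2, PPh3, imidazole, Et2O/MeCN, 0 °C
Reagents that add atoms: iodine, II
Why: Appel iodination of the primary alcohol proceeds at carbon remote from the stereocentre.

Step 17
Reactants: 16 oxolane-2-carbaldehyde; 22 (S)-4-iodo-3-methylbut-1-ene
Product: 25 (S)-carbinol, via alkyllithium 23 (not isolated), via Grignard reagent 24 (not isolated)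
Conditions: 22, t-BuLi, Et2O, −78 °C; MgBr2·OEt2; then 16, CH2Cl2, −78 °C
Reagents that add atoms: none
Why: Cram-chelate Grignard addition, in which magnesium bridges the aldehyde oxygen and the ring oxygen and the nucleophile enters from the side of the C2 hydrogen, away from C3 and its silyloxy group, so the new carbinol should have the S configuration required for the methoxy carbon.

Step 18
Reactants: 25 (S)-carbinol
Product: 26 methyl ether tosylate
Conditions: MeOTf, 2,6-di-tert-butyl-4-methylpyridine, CH2Cl2, rt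
Reagents that add atoms: methyl triflate, COS(=O)(=O)C(F)(F)F
Why: O-Methylation under non-basic conditions avoids an alkoxide that could attack the cis CH2OTs group or the bromide.

Step 19
Reactants: 26 methyl ether tosylate
Product: 27 5-methyl oxolane alkene
Conditions: LiEt3BH, THF, 0 → 50 °C
Reagents that add atoms: none
Why: Hydride displacement of the primary sulfonate turns the former tether carbon into the C5 methyl; the secondary bromide has no anti β-hydrogen (the C3 hydrogen is syn, C5 is quaternary) and its backside is shielded by two cis neighbours, so it should survive.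

Step 20
Reactants: 28 ethyl 2-chloro-1,3-oxazole-4-carboxylate
Product: 29 2-chloro-N-methoxy-N-methyl-1,3-oxazole-4-carboxamide
Conditions: MeNH(OMe)·HCl, i-PrMgCl, THF, −20 °C
Reagents that add atoms: N,O-dimethylhydroxylamine hydrochloride, CNOC.Cl
Why: Magnesium-amide aminolysis of the ester gives the Weinreb amide at a temperature at which the 2-chloride is not substituted.

Step 21
Reactants: 29 2-chloro-N-methoxy-N-methyl-1,3-oxazole-4-carboxamide
Product: 30 1-(2-chloro-1,3-oxazol-4-yl)ethan-1-one
Conditions: MeMgBr, THF, −78 → 0 °C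
Reagents that add atoms: methylmagnesium bromide, C[Mg]Br
Why: Single Grignard addition to the Weinreb amide gives the methyl ketone through the stable chelated intermediate.

Step 22
Reactants: 30 1-(2-chloro-1,3-oxazol-4-yl)ethan-1-one
Product: 31 (E)-3-(2-chloro-1,3-oxazol-4-yl)-N-methoxy-N-methylbut-2-enamide
Conditions: (EtO)2P(O)CH2C(O)N(OMe)Me, NaH, THF, 0 °C → rt
Reagents that add atoms: diethyl [2-(methoxy(methyl)amino)-2-oxoethyl]phosphonate, CCOP(=O)(CC(=O)N(C)OC)OCC
Why: Horner–Wadsworth–Emmons olefination of the heteroaryl methyl ketone should place the carboxamide trans to the larger oxazolyl group, which sets the E trisubstituted alkene.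

Step 23
Reactants: 31 (E)-3-(2-chloro-1,3-oxazol-4-yl)-N-methoxy-N-methylbut-2-enamide
Product: 32 (E)-3-(2-chloro-1,3-oxazol-4-yl)but-2-enal
Conditions: i-Bu2AlH, THF, −78 °C
Reagents that add atoms: none
Why: Reduction of the unsaturated Weinreb amide gives the enal directly without erosion of the alkene geometry.

Step 24
Reactants: 32 (E)-3-(2-chloro-1,3-oxazol-4-yl)but-2-enal
Product: 33 (2E,4R,5S)-2-(2-chloro-1,3-oxazol-4-yl)-5-methylhepta-2,6-dien-4-ol
Conditions: cis-2-butene, KOt-Bu, n-BuLi, THF, −78 → −45 °C; (+)-Ipc2BOMe; BF3·OEt2; 32, −78 °C; NaOH, H2O2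
Reagents that add atoms: cis-but-2-ene, C/C=C\C
Why: Brown crotylboration, in which the Z-crotylborane gives the syn relation through the closed chair transition state and the isopinocampheyl groups of the (+)-reagent should direct attack to the Re face of the enal, giving the 4R,5S alcohol.

Step 25
Reactants: 33 (2E,4R,5S)-2-(2-chloro-1,3-oxazol-4-yl)-5-methylhepta-2,6-dien-4-ol
Product: 34 (2E,4R,5S)-4-[(tert-butyldimethylsilyl)oxy]-2-(2-chloro-1,3-oxazol-4-yl)-5-methylhepta-2,6-diene
Conditions: t-BuMe2SiOTf, 2,6-lutidine, CH2Cl2, −78 °C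
Reagents that add atoms: tert-butyldimethylsilyl triflate, CC(C)(C)[Si](C)(C)OS(=O)(=O)C(F)(F)F
Why: Silylation gives a TBS ether that outlasts the later selective removal of the triethylsilyl and PMB groups.

Step 26
Reactants: 27 5-methyl oxolane alkene; 34 silylated 2-chlorooxazole diene
Product: 36 coupled oxazole, via B-alkyl-9-BBN borane 35 (not isolated)
Conditions: 27, 9-BBN, THF, rt; then K3PO4 (aq.), 34, Pd(OAc)2, SPhos, THF/H2O, 60 °C
Reagents that add atoms: none
Why: Anti-Markovnikov hydroboration of the only alkene of 27, quenching of excess borane by the aqueous base, and B-alkyl Suzuki–Miyaura coupling at the activated 2-chloride make the CH2–oxazole bond; the hindered secondary bromide should not add oxidatively to zerovalent palladium.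

Step 27
Reactants: 36 coupled oxazole
Product: 37 C3 alcohol
Conditions: PPTS, MeOH/CH2Cl2, 0 °C
Reagents that add atoms: none
Why: Mild acid methanolysis removes the triethylsilyl ether in the presence of the TBS and PMB ethers, and the acidic medium cannot close the bromohydrin to an epoxide.

Step 28
Reactants: 37 C3 alcohol
Product: 38 acrylate
Conditions: CH2=CHCOCl, i-Pr2NEt, CH2Cl2, −20 → 0 °C
Reagents that add atoms: acryloyl chloride, C=CC(Cl)=O
Why: Acylation by the small, reactive acid chloride suits the hindered secondary alcohol, and the weak amine base does not generate an alkoxide.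

Step 29
Reactants: 38 acrylate
Product: 39 macrolactone PMB ether
Conditions: second-generation Hoveyda–Grubbs catalyst (10 mol %), toluene (1 mM), 80 °C
Reagents that add atoms: none
Why: Ring-closing metathesis between the acrylate and the terminal vinyl group closes the 18-membered ring with loss of ethene, and the conjugated disubstituted alkene should form as the E isomer while the trisubstituted alkene stays inert.

Step 30
Reactants: 39 macrolactone PMB ether
Product: 40 macrolactone primary alcohol
Conditions: DDQ, CH2Cl2/pH 7 buffer, 0 °C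
Reagents that add atoms: none
Why: Oxidative PMB cleavage frees only the primary alcohol, since the silyl ether, enoate and bromide are inert to DDQ.

Step 31
Reactants: 40 macrolactone primary alcohol
Product: 41 macrolactone aldehyde
Conditions: Dess–Martin periodinane, pyridine, CH2Cl2, 0 °C → rt
Reagents that add atoms: none
Why: Neutral Dess–Martin oxidation gives the β-alkoxy aldehyde without base that could open the oxolane by β-elimination.

Step 32
Reactants: 42 (S)-citramalic acid
Product: 43 2-[(4S)-2,2,4-trimethyl-5-oxo-1,3-dioxolan-4-yl]acetic acid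
Conditions: Me2C(OMe)2, TsOH (cat.), rt
Reagents that add atoms: 2,2-dimethoxypropane, COC(C)(C)OC
Why: Acetalisation ties the tertiary hydroxyl and the adjacent carboxyl into a dioxolanone and leaves only the remote carboxyl free; the chiral-pool stereocentre is untouched.

Step 33
Reactants: 43 2-[(4S)-2,2,4-trimethyl-5-oxo-1,3-dioxolan-4-yl]acetic acid
Product: 44 (5S)-5-(2-hydroxyethyl)-2,2,5-trimethyl-1,3-dioxolan-4-one
Conditions: BH3·SMe2, THF, 0 °C → rt; MeOH
Reagents that add atoms: none
Why: Borane reduces the free carboxylic acid chemoselectively in the presence of the lactone-like dioxolanone carbonyl.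

Step 34
Reactants: 44 (5S)-5-(2-hydroxyethyl)-2,2,5-trimethyl-1,3-dioxolan-4-one
Product: 45 (5S)-5-(2-iodoethyl)-2,2,5-trimethyl-1,3-dioxolan-4-one
Conditions: I2, PPh3, imidazole, CH2Cl2, 0 °C
Reagents that add atoms: iodine, II
Why: Appel iodination of the primary alcohol under neutral conditions that keep the dioxolanone closed.

Step 35
Reactants: 45 (5S)-5-(2-iodoethyl)-2,2,5-trimethyl-1,3-dioxolan-4-one
Product: 46 {2-[(4S)-2,2,4-trimethyl-5-oxo-1,3-dioxolan-4-yl]ethyl}triphenylphosphonium iodide
Conditions: PPh3, MeCN, 80 °C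
Reagents that add atoms: triphenylphosphine, c1ccc(cc1)P(c1ccccc1)c1ccccc1
Why: Quaternisation of triphenylphosphine by the unhindered primary iodide gives the Wittig salt.

Step 36
Reactants: 41 macrolactone aldehyde; 46 dioxolanone phosphonium iodide
Product: 48 protected Z-alkene, via phosphorus ylide 47 (not isolated)
Conditions: 46, NaN(SiMe3)2, THF, −78 °C; then 41, −78 → −20 °C
Reagents that add atoms: none
Why: Wittig olefination with a non-stabilised ylide under kinetic conditions should give the Z-alkene; protection of the tertiary oxygen avoids the E-directing effect of a free γ-oxido group, and the α-quaternary dioxolanone carbonyl is too hindered to acylate the ylide at low temperature.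

Step 37
Reactants: 48 protected Z-alkene
Product: 49 CNP0163177.2 (target)
Conditions: HF (48% aq.), MeCN, 0 °C → rt
Reagents that add atoms: none
Why: Aqueous acidic fluoride removes the TBS ether and hydrolyses the acetone acetal of the dioxolanone to the free α-hydroxy acid, under conditions that cannot form an alkoxide next to the bromide or saponify the macrolactone.

**Compound list**
Oxolane numbering used in the names: O1, C2 (carbon substituent), C3 (oxygen), C4 (bromine), C5 (quaternary). In every oxolane from 13 on, the C2 substituent and the one-carbon group on C5 (CH2O or CH3) are cis, C3–O is trans to the C2 substituent, and C4–Br is trans to C3–O; absolute configuration as in the SMILES.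

1 | but-3-en-1-ol | C=CCCO | starting material
2 | 4-methoxybenzyl chloride | COc1ccc(CCl)cc1 | starting material
3 | 1-[(but-3-en-1-yloxy)methyl]-4-methoxybenzene | C=CCCOCc1ccc(OC)cc1 | intermediate
4 | rac-4-[(4-methoxybenzyl)oxy]butane-1,2-diol (racemic, no stereodescriptor) | OCC(O)CCOCc1ccc(OC)cc1 | intermediate
5 | rac-2-hydroxy-4-[(4-methoxybenzyl)oxy]butyl bromoacetate | BrCC(=O)OCC(O)CCOCc1ccc(OC)cc1 | intermediate
6 | rac-2-hydroxy-4-[(4-methoxybenzyl)oxy]butyl diazoacetate | [N-]=[N+]=CC(=O)OCC(O)CCOCc1ccc(OC)cc1 | intermediate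
7 | 4-[(4-methoxybenzyl)oxy]-2-oxobutyl diazoacetate (achiral) | [N-]=[N+]=CC(=O)OCC(=O)CCOCc1ccc(OC)cc1 | intermediate
8 | but-3-yn-2-one | CC(=O)C#C | starting material
9 | (E)-4-bromobut-3-en-2-one | CC(=O)/C=C/Br | intermediate
10 | (E)-2-bromoethenyl acetate | CC(=O)O/C=C/Br | intermediate
11 | six-membered carbonyl ylide (5-{2-[(4-methoxybenzyl)oxy]ethyl}-2-oxo-1,4-dioxan-3-ide with oxocarbenium at C5=O4) | [CH-]1C(=O)OCC(CCOCc2ccc(OC)cc2)=[O+]1 | intermediate
12 | 7-exo-acetoxy-6-endo-bromo-5-{2-[(4-methoxybenzyl)oxy]ethyl}-3,8-dioxabicyclo[3.2.1]octan-2-one | CC(=O)O[C@@H]1[C@@H]2O[C@](COC2=O)(CCOCc3ccc(OC)cc3)[C@H]1Br | intermediate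
13 | 4-bromo-3-hydroxy-5-(hydroxymethyl)-N-methoxy-N-methyl-5-{2-[(4-methoxybenzyl)oxy]ethyl}oxolane-2-carboxamide | O[C@@H]1[C@@H](C(=O)N(C)OC)O[C@](CO)(CCOCc2ccc(OC)cc2)[C@H]1Br | intermediate
14 | the 5-(tosyloxymethyl) analogue of 13 | O[C@@H]1[C@@H](C(=O)N(C)OC)O[C@](COS(=O)(=O)c2ccc(C)cc2)(CCOCc3ccc(OC)cc3)[C@H]1Br | intermediate
15 | the 3-O-triethylsilyl ether of 14 | CC[Si](CC)(CC)O[C@@H]1[C@@H](C(=O)N(C)OC)O[C@](COS(=O)(=O)c2ccc(C)cc2)(CCOCc3ccc(OC)cc3)[C@H]1Br | intermediate
16 | 4-bromo-5-{2-[(4-methoxybenzyl)oxy]ethyl}-5-(tosyloxymethyl)-3-(triethylsilyloxy)oxolane-2-carbaldehyde | CC[Si](CC)(CC)O[C@@H]1[C@@H](C=O)O[C@](COS(=O)(=O)c2ccc(C)cc2)(CCOCc3ccc(OC)cc3)[C@H]1Br | intermediate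
17 | methyl (R)-3-hydroxy-2-methylpropanoate | OC[C@@H](C)C(=O)OC | starting material
18 | methyl (R)-3-[(tert-butyldiphenylsilyl)oxy]-2-methylpropanoate | CC(C)(C)[Si](c1ccccc1)(c1ccccc1)OC[C@@H](C)C(=O)OC | intermediate
19 | (R)-3-[(tert-butyldiphenylsilyl)oxy]-2-methylpropanal | CC(C)(C)[Si](c1ccccc1)(c1ccccc1)OC[C@@H](C)C=O | intermediate
20 | (S)-tert-butyl[(2-methylbut-3-en-1-yl)oxy]diphenylsilane | CC(C)(C)[Si](c1ccccc1)(c1ccccc1)OC[C@@H](C)C=C | intermediate
21 | (S)-2-methylbut-3-en-1-ol | OC[C@@H](C)C=C | intermediate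
22 | (S)-4-iodo-3-methylbut-1-ene | IC[C@@H](C)C=C | intermediate
23 | [(R)-2-methylbut-3-en-1-yl]lithium | [Li]C[C@@H](C)C=C | intermediate
24 | [(S)-2-methylbut-3-en-1-yl]magnesium bromide | Br[Mg]C[C@@H](C)C=C | intermediate
25 | oxolane of 16 with C2 = (1S,3R)-1-hydroxy-3-methylpent-4-en-1-yl | CC[Si](CC)(CC)O[C@@H]1[C@@H]([C@@H](O)C[C@@H](C)C=C)O[C@](COS(=O)(=O)c2ccc(C)cc2)(CCOCc3ccc(OC)cc3)[C@H]1Br | intermediate
26 | the O-methyl ether of 25 (C2 = (1S,3R)-1-methoxy-3-methylpent-4-en-1-yl) | CC[Si](CC)(CC)O[C@@H]1[C@@H]([C@@H](OC)C[C@@H](C)C=C)O[C@](COS(=O)(=O)c2ccc(C)cc2)(CCOCc3ccc(OC)cc3)[C@H]1Br | intermediate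
27 | 4-bromo-2-[(1S,3R)-1-methoxy-3-methylpent-4-en-1-yl]-5-methyl-5-{2-[(4-methoxybenzyl)oxy]ethyl}-3-(triethylsilyloxy)oxolane | CC[Si](CC)(CC)O[C@@H]1[C@@H]([C@@H](OC)C[C@@H](C)C=C)O[C@](C)(CCOCc2ccc(OC)cc2)[C@H]1Br | intermediate
28 | ethyl 2-chloro-1,3-oxazole-4-carboxylate | CCOC(=O)c1coc(Cl)n1 | starting material
29 | 2-chloro-N-methoxy-N-methyl-1,3-oxazole-4-carboxamide | CON(C)C(=O)c1coc(Cl)n1 | intermediate
30 | 1-(2-chloro-1,3-oxazol-4-yl)ethan-1-one | CC(=O)c1coc(Cl)n1 | intermediate
31 | (E)-3-(2-chloro-1,3-oxazol-4-yl)-N-methoxy-N-methylbut-2-enamide | Clc1nc(co1)/C(C)=C/C(=O)N(C)OC | intermediate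
32 | (E)-3-(2-chloro-1,3-oxazol-4-yl)but-2-enal | Clc1nc(co1)/C(C)=C/C=O | intermediate
33 | (2E,4R,5S)-2-(2-chloro-1,3-oxazol-4-yl)-5-methylhepta-2,6-dien-4-ol | Clc1nc(co1)/C(C)=C/[C@H](O)[C@@H](C)C=C | intermediate
34 | (2E,4R,5S)-4-[(tert-butyldimethylsilyl)oxy]-2-(2-chloro-1,3-oxazol-4-yl)-5-methylhepta-2,6-diene | Clc1nc(co1)/C(C)=C/[C@H](O[Si](C)(C)C(C)(C)C)[C@@H](C)C=C | intermediate
35 | B-alkyl-9-borabicyclo[3.3.1]nonane from 27 (boron on the terminal carbon) | CC[Si](CC)(CC)O[C@@H]1[C@@H]([C@@H](OC)C[C@@H](C)CCB2C3CCCC2CCC3)O[C@](C)(CCOCc4ccc(OC)cc4)[C@H]1Br | intermediate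
36 | oxolane 27 whose pentenyl terminus is bonded to C2 of the oxazole of 34 (2-alkyl-4-alkenyloxazole; TES, TBS and PMB ethers) | CC[Si](CC)(CC)O[C@@H]1[C@@H]([C@@H](OC)C[C@@H](C)CCc2nc(co2)/C(C)=C/[C@H](O[Si](C)(C)C(C)(C)C)[C@@H](C)C=C)O[C@](C)(CCOCc3ccc(OC)cc3)[C@H]1Br | intermediate
37 | 36 with free C3 hydroxyl | O[C@@H]1[C@@H]([C@@H](OC)C[C@@H](C)CCc2nc(co2)/C(C)=C/[C@H](O[Si](C)(C)C(C)(C)C)[C@@H](C)C=C)O[C@](C)(CCOCc3ccc(OC)cc3)[C@H]1Br | intermediate
38 | C3 acrylate of 37 | C=CC(=O)O[C@@H]1[C@@H]([C@@H](OC)C[C@@H](C)CCc2nc(co2)/C(C)=C/[C@H](O[Si](C)(C)C(C)(C)C)[C@@H](C)C=C)O[C@](C)(CCOCc3ccc(OC)cc3)[C@H]1Br | intermediate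
39 | 18-membered E-enoate macrolactone with allylic OTBS and a CH2CH2OPMB chain on C5 | CO[C@H]1C[C@@H](C)CCc2nc(co2)/C(C)=C/[C@H](O[Si](C)(C)C(C)(C)C)[C@@H](C)/C=C/C(=O)O[C@@H]3[C@@H]1O[C@](C)(CCOCc4ccc(OC)cc4)[C@H]3Br | intermediate
40 | macrolactone with CH2CH2OH on C5 | CO[C@H]1C[C@@H](C)CCc2nc(co2)/C(C)=C/[C@H](O[Si](C)(C)C(C)(C)C)[C@@H](C)/C=C/C(=O)O[C@@H]3[C@@H]1O[C@](C)(CCO)[C@H]3Br | intermediate
41 | macrolactone with CH2CHO on C5 | CO[C@H]1C[C@@H](C)CCc2nc(co2)/C(C)=C/[C@H](O[Si](C)(C)C(C)(C)C)[C@@H](C)/C=C/C(=O)O[C@@H]3[C@@H]1O[C@](C)(CC=O)[C@H]3Br | intermediate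
42 | (S)-citramalic acid [(S)-2-hydroxy-2-methylbutanedioic acid] | OC(=O)C[C@](C)(O)C(=O)O | starting material
43 | 2-[(4S)-2,2,4-trimethyl-5-oxo-1,3-dioxolan-4-yl]acetic acid | OC(=O)C[C@]1(C)OC(C)(C)OC1=O | intermediate
44 | (5S)-5-(2-hydroxyethyl)-2,2,5-trimethyl-1,3-dioxolan-4-one | OCC[C@]1(C)OC(C)(C)OC1=O | intermediate
45 | (5S)-5-(2-iodoethyl)-2,2,5-trimethyl-1,3-dioxolan-4-one | ICC[C@]1(C)OC(C)(C)OC1=O | intermediate
46 | {2-[(4S)-2,2,4-trimethyl-5-oxo-1,3-dioxolan-4-yl]ethyl}triphenylphosphonium iodide | [I-].c1ccccc1[P+](c1ccccc1)(c1ccccc1)CC[C@]2(C)OC(C)(C)OC2=O | intermediate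
47 | the phosphorus ylide of 46 | c1ccccc1P(c1ccccc1)(c1ccccc1)=CC[C@]2(C)OC(C)(C)OC2=O | intermediate
48 | macrolactone with the Z side chain, dioxolanone-protected hydroxy acid and allylic OTBS | CO[C@H]1C[C@@H](C)CCc2nc(co2)/C(C)=C/[C@H](O[Si](C)(C)C(C)(C)C)[C@@H](C)/C=C/C(=O)O[C@@H]3[C@@H]1O[C@](C)(C/C=C\C[C@]4(C)OC(C)(C)OC4=O)[C@H]3Br | intermediate
49 | CNP0163177.2 | CO[C@H]1C[C@@H](C)CCc2nc(co2)/C(C)=C/[C@H](O)[C@@H](C)/C=C/C(=O)O[C@@H]2[C@@H]1O[C@](C)(C/C=C\C[C@](C)(O)C(=O)O)[C@H]2Br | target

**Step count and risks**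

Total: 37 steps. Longest linear sequence: 20 steps (1–4, 7–11, 17–19, 26–31, 36, 37).

Steps most likely to fail:

1. Step 7 (proposed new method). What may go wrong: the deactivated bromo enol ester traps the ylide too slowly, so that 1,4-proton shift or dimerisation of the ylide takes over; the exo/endo orientation of the trans alkene inverts; or the catalyst selects the faces poorly. Fallback by known chemistry, setting out from 4-methoxybenzyl chloride 2 and returning at 27. Etherification of commercial but-3-yn-1-ol with 2 (NaH) would give 1-[(but-3-yn-1-yloxy)methyl]-4-methoxybenzene F1. Negishi carboalumination (AlMe3, Cp2ZrCl2) and iodinolysis would give the (E)-vinyl iodide F2. Iodine–lithium exchange (t-BuLi), transmetalation with ZnBr2 and Felkin-selective addition to commercial (R)-2,3-O-isopropylideneglyceraldehyde would give the anti allylic alcohol F3. Aqueous acetic acid would give the triol F4, and pivaloyl chloride/pyridine at the primary hydroxyl the diol pivalate F5. NBS would then bring about the 5-endo bromoetherification (anti addition across the E-alkene, 2,5-trans closure), giving the bromo-oxolane F6 with all four ring stereocentres. Et3SiOTf/2,6-lutidine would give the silyl ether F7, i-Bu2AlH the primary alcohol F8, and Dess–Martin oxidation the aldehyde F9. Addition of Grignard reagent 24 as in step 17 would give the carbinol F10, and O-methylation as in step 18 would give 27.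

2. Step 19. What may go wrong: displacement at the neopentyl-type carbon is slow, so that S–O cleavage of the sulfonate or hydride attack at the secondary bromide competes. Fallback, setting out from 26 and returning at 27: Finkelstein exchange (NaI, DMF, 80 °C) would give the primary iodide F11, and radical chain reduction with one equivalent of Bu3SnH (Et3B/air, toluene, 0 °C), which abstracts the primary iodine much faster than the secondary bromine, would give 27.

3. Step 29. What may go wrong: intermolecular metathesis (oligomerisation) outruns ring closure, E/Z mixtures form, or the oxazole nitrogen sequesters the catalyst. Fallback, setting out from 36 and returning at 39: cross-metathesis of the terminal vinyl group with acrylic acid (second-generation Hoveyda–Grubbs catalyst, CH2Cl2, 40 °C) would give the E-enoic acid F12; PPTS/MeOH would give the seco acid F13; Yamaguchi macrolactonisation (2,4,6-trichlorobenzoyl chloride, Et3N, THF; then DMAP, toluene, high dilution) would give 39.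

Further compounds
F1 | step 7 | 1-[(but-3-yn-1-yloxy)methyl]-4-methoxybenzene | C#CCCOCc1ccc(OC)cc1
F2 | step 7 | (E)-1-{[(4-iodo-3-methylbut-3-en-1-yl)oxy]methyl}-4-methoxybenzene | I/C=C(C)/CCOCc1ccc(OC)cc1
F3 | step 7 | (1S,2E)-1-[(4R)-2,2-dimethyl-1,3-dioxolan-4-yl]-5-[(4-methoxybenzyl)oxy]-3-methylpent-2-en-1-ol (anti adduct) | O[C@@H](/C=C(C)/CCOCc1ccc(OC)cc1)[C@H]2COC(C)(C)O2
F4 | step 7 | anti triol from F3 after acetonide removal | O[C@@H](/C=C(C)/CCOCc1ccc(OC)cc1)[C@@H](CO)O
F5 | step 7 | primary pivalate of F4 | O[C@@H](/C=C(C)/CCOCc1ccc(OC)cc1)[C@@H](COC(=O)C(C)(C)C)O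
F6 | step 7 | 4-bromo-3-hydroxy-5-methyl-5-{2-[(4-methoxybenzyl)oxy]ethyl}oxolan-2-ylmethyl pivalate | O[C@@H]1[C@@H](COC(=O)C(C)(C)C)O[C@](C)(CCOCc2ccc(OC)cc2)[C@H]1Br
F7 | step 7 | 3-O-triethylsilyl ether of F6 | CC[Si](CC)(CC)O[C@@H]1[C@@H](COC(=O)C(C)(C)C)O[C@](C)(CCOCc2ccc(OC)cc2)[C@H]1Br
F8 | step 7 | [4-bromo-5-methyl-5-{2-[(4-methoxybenzyl)oxy]ethyl}-3-(triethylsilyloxy)oxolan-2-yl]methanol | CC[Si](CC)(CC)O[C@@H]1[C@@H](CO)O[C@](C)(CCOCc2ccc(OC)cc2)[C@H]1Br
F9 | step 7 | 4-bromo-5-methyl-5-{2-[(4-methoxybenzyl)oxy]ethyl}-3-(triethylsilyloxy)oxolane-2-carbaldehyde | CC[Si](CC)(CC)O[C@@H]1[C@@H](C=O)O[C@](C)(CCOCc2ccc(OC)cc2)[C@H]1Br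
F10 | step 7 | oxolane of F9 with C2 = (1S,3R)-1-hydroxy-3-methylpent-4-en-1-yl | CC[Si](CC)(CC)O[C@@H]1[C@@H]([C@@H](O)C[C@@H](C)C=C)O[C@](C)(CCOCc2ccc(OC)cc2)[C@H]1Br
F11 | step 19 | the 5-(iodomethyl) analogue of 26 | CC[Si](CC)(CC)O[C@@H]1[C@@H]([C@@H](OC)C[C@@H](C)C=C)O[C@](CI)(CCOCc2ccc(OC)cc2)[C@H]1Br
F12 | step 29 | E-enoic acid from cross-metathesis of 36 with acrylic acid (C3 OTES retained) | CC[Si](CC)(CC)O[C@@H]1[C@@H]([C@@H](OC)C[C@@H](C)CCc2nc(co2)/C(C)=C/[C@H](O[Si](C)(C)C(C)(C)C)[C@@H](C)/C=C/C(O)=O)O[C@](C)(CCOCc3ccc(OC)cc3)[C@H]1Br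
F13 | step 29 | seco acid (F12 with free C3 hydroxyl) | O[C@@H]1[C@@H]([C@@H](OC)C[C@@H](C)CCc2nc(co2)/C(C)=C/[C@H](O[Si](C)(C)C(C)(C)C)[C@@H](C)/C=C/C(O)=O)O[C@](C)(CCOCc3ccc(OC)cc3)[C@H]1Br
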